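The target is assembled from an aryl decalin and a ring C/D allylic picolinate, joined at the end by an anti SN2′ alkylation. The decalin rests on one bond of ring A: that between its quaternary carbon C5 (CH3, ArCH2) and the A/B fusion CH C4a (numbering of 29), which is allylic to the ring A alkene. A lactone Ireland–Claisen rearrangement makes this bond, closes ring A, sets both stereocentres and moves the ring B alkene into ring A in a single operation; the lactone carbonyl later becomes the quaternary methyl. The precursor is a cis-4-methyl-6-cyclohexenyl δ-lactone with the arylmethyl group at C3 and the ring B quaternary centre bearing a silyloxyethyl arm.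

Key step: step 11

Ring labels: ring A = aryl-bearing cyclohexene; ring B = its fused partner; ring C = ring with the two vicinal methyl groups; ring D = gem-dimethylcyclohexene. Lactone locants: O1, C2(=O), C3, C4, C5, C6; cyclohexenyl locants C1′=C2′, quaternary C6′.

Remark: C3 of lactone 20 becomes trigonal in the ketene acetal, so its configuration is not critical; (3S,4R,6R,6′S)-20 and (1S,2R,5S,8aR)-24 are the configurations that map onto the target.

Assumption: methyl hydrogen (R)-3-methylglutarate (11) is taken as a commercial compound (it is also available by enzymatic desymmetrisation of dimethyl 3-methylglutarate).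

Assumption: the target is isolated as the free bis(hydrogen sulfate) as drawn; its salts differ only in the counter-ion.

Step 1
Reactants: 1 2-methylcyclohexan-1-one
Product: 2 trimethyl[(2-methylcyclohex-1-en-1-yl)oxy]silane
Conditions: Me3SiCl, NaI, Et3N, MeCN, 25 °C
Reagents that add atoms: chlorotrimethylsilane, C[Si](C)(C)Cl
Why: Me3SiI formed in situ with Et3N enolises the ketone reversibly, so the more substituted silyl enol ether should predominate (thermodynamic silyl enol ether formation), the minor regioisomer being removed by distillation.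

Step 2
Reactants: 2 trimethyl[(2-methylcyclohex-1-en-1-yl)oxy]silane; 3 allyl chloroformate
Product: 5 allyl 2-methylcyclohex-1-en-1-yl carbonate, via lithium enolate 4 (not isolated)
Conditions: MeLi, THF, 0 °C; then 3, −78 °C
Reagents that add atoms: none
Why: MeLi cleaves the O–Si bond to the regiodefined lithium enolate, which is acylated on oxygen by the chloroformate at low temperature (enolate O-acylation).

Step 3
Reactants: 5 allyl 2-methylcyclohex-1-en-1-yl carbonate
Product: 6 (2S)-2-allyl-2-methylcyclohexan-1-one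
Conditions: Pd2(dba)3 (2.5 mol %), (S)-t-Bu-PHOX (6 mol %), THF, 25 °C
Reagents that add atoms: none
Why: Zerovalent palladium ionises the allyl carbonate, CO2 is lost and the enolate recombines with the PHOX-bound allylpalladium fragment on one enantioface (Tsuji decarboxylative asymmetric allylic alkylation), the (S)-ligand giving the (S)-quaternary centre.

Step 4
Reactants: 6 (2S)-2-allyl-2-methylcyclohexan-1-one
Product: 8 (2S)-2-(2-hydroxyethyl)-2-methylcyclohexan-1-one, via keto aldehyde 7 (not isolated)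
Conditions: O3, CH2Cl2/MeOH, −78 °C; Me2S, −78 → 25 °C; then NaBH4, −78 °C
Reagents that add atoms: ozone, [O-][O+]=O
Why: Ozonolysis cleaves the terminal alkene and the resulting aldehyde is reduced by NaBH4 at −78 °C much faster than the hindered α-quaternary ketone (ozonolysis followed by chemoselective borohydride reduction), the quaternary centre being untouched.

Step 5
Reactants: 8 (2S)-2-(2-hydroxyethyl)-2-methylcyclohexan-1-one
Product: 9 (2S)-2-methyl-2-{2-[tri(propan-2-yl)silyloxy]ethyl}cyclohexan-1-one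
Conditions: i-Pr3SiCl, imidazole, DMF, 25 °C
Reagents that add atoms: chlorotri(propan-2-yl)silane, CC(C)[Si](Cl)(C(C)C)C(C)C
Why: Imidazole-promoted silylation of the primary alcohol (silyl ether protection) gives a bulky ether that should survive the organolithium, hydride and enolate steps that follow.

Step 6
Reactants: 9 (2S)-2-methyl-2-{2-[tri(propan-2-yl)silyloxy]ethyl}cyclohexan-1-one
Product: 10 2,4,6-tri(propan-2-yl)benzenesulfonyl hydrazone of ketone 9
Conditions: 2,4,6-(i-Pr)3C6H2SO2NHNH2, HCl (cat.), THF, 25 °C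
Reagents that add atoms: 2,4,6-tri(propan-2-yl)benzenesulfonohydrazide, CC(C)c1cc(C(C)C)c(S(=O)(=O)NN)c(C(C)C)c1
Why: Acid-catalysed condensation (hydrazone formation) places the N–S unit anti to the quaternary carbon and therefore syn to the only α-CH2 group, as the Shapiro reaction requires.

Step 7
Reactants: 11 methyl hydrogen (R)-3-methylglutarate
Product: 12 methyl (3S)-5-chloro-3-methyl-5-oxopentanoate
Conditions: (COCl)2, DMF (cat.), CH2Cl2, 0 → 25 °C
Reagents that add atoms: oxalyl chloride, ClC(=O)C(=O)Cl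
Why: Oxalyl chloride with catalytic DMF converts the free acid into the acid chloride (Vilsmeier-type activation) without touching the methyl ester or the stereocentre, whose descriptor changes only because the priorities change.

Step 8
Reactants: 10 2,4,6-tri(propan-2-yl)benzenesulfonyl hydrazone of ketone 9; 12 methyl (3S)-5-chloro-3-methyl-5-oxopentanoate
Product: 15 methyl (3R)-3-methyl-5-[(6S)-6-methyl-6-{2-[tri(propan-2-yl)silyloxy]ethyl}cyclohex-1-en-1-yl]-5-oxopentanoate, via vinyllithium 13 (not isolated), via vinylzinc chloride 14 (not isolated)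
Conditions: n-BuLi (2.1 equiv), THF, −78 → 0 °C; ZnCl2, −78 → 0 °C; then 12, Pd(PPh3)4 (5 mol %), 0 → 25 °C
Reagents that add atoms: none
Why: Double deprotonation with loss of sulfinate and N2 gives the vinyllithium regiospecifically (Shapiro reaction), and after transmetallation to zinc a palladium-catalysed acylation (Negishi ketone synthesis) joins it to the acid chloride while sparing the methyl ester.

Step 9
Reactants: 15 methyl (3R)-3-methyl-5-[(6S)-6-methyl-6-{2-[tri(propan-2-yl)silyloxy]ethyl}cyclohex-1-en-1-yl]-5-oxopentanoate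
Product: 17 (4R,6R)-4-methyl-6-[(6S)-6-methyl-6-{2-[tri(propan-2-yl)silyloxy]ethyl}cyclohex-1-en-1-yl]oxan-2-one, via hydroxy ester 16 (not isolated)
Conditions: (S)-Me-CBS oxazaborolidine (0.2 equiv), BH3·SMe2, THF, −30 °C; MeOH; then PPTS (cat.), toluene, 50 °C
Reagents that add atoms: none
Why: The oxazaborolidine–borane complex delivers hydride with the cyclohexenyl group as the large substituent (Corey–Bakshi–Shibata reduction), so the (S)-catalyst should set the (5R)-carbinol by reagent control, and the δ-hydroxy ester then closes to the lactone under mild acid (lactonisation), giving the cis-4,6-disubstituted ring.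

Step 10
Reactants: 17 (4R,6R)-4-methyl-6-[(6S)-6-methyl-6-{2-[tri(propan-2-yl)silyloxy]ethyl}cyclohex-1-en-1-yl]oxan-2-one; 18 2,5-dimethoxybenzyl chloride
Product: 20 (3S,4R,6R)-3-[(2,5-dimethoxyphenyl)methyl]-4-methyl-6-[(6S)-6-methyl-6-{2-[tri(propan-2-yl)silyloxy]ethyl}cyclohex-1-en-1-yl]oxan-2-one, via lithium enolate 19 (not isolated)
Conditions: LiN(i-Pr)2, THF, −78 °C; then 18, Bu4NI (cat.), DMPU, −78 → −20 °C
Reagents that add atoms: none
Why: The lithium enolate of the δ-lactone is alkylated by the benzylic halide (iodide formed in situ) anti to the C4 methyl group (enolate alkylation), and this C3 centre becomes trigonal again in step 11.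

Step 11
Reactants: 20 (3S,4R,6R)-3-[(2,5-dimethoxyphenyl)methyl]-4-methyl-6-[(6S)-6-methyl-6-{2-[tri(propan-2-yl)silyloxy]ethyl}cyclohex-1-en-1-yl]oxan-2-one
Product: 24 (1S,2R,5S,8aR)-1-[(2,5-dimethoxyphenyl)methyl]-2,5-dimethyl-5-{2-[tri(propan-2-yl)silyloxy]ethyl}-1,2,3,5,6,7,8,8a-octahydronaphthalene-1-carboxylic acid, via lithium enolate 21 (not isolated), via silyl ketene acetal 22 (not isolated), via silyl ester 23 (not isolated)
Conditions: LiN(i-Pr)2, THF, −78 °C; Me3SiCl/Et3N, −78 → 25 °C; toluene, 110 °C; then 1 M HCl (aq), 25 °C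
Reagents that add atoms: none
Why: The trimethylsilyl ketene acetal 22, whose geometry is fixed because the enol double bond is endocyclic, undergoes a concerted [3,3] sigmatropic shift (Ireland–Claisen rearrangement) in which C3 of the lactone bonds to C2′ of the cyclohexenyl group while the C6–O bond breaks and the alkene moves to C6=C1′. The closest known reaction type is the ring-contracting Ireland–Claisen rearrangement of alkenyl-substituted lactone silyl ketene acetals to cycloalkene carboxylic acids. Ring A closes as a six-membered carbocycle by this ring contraction: because C3 and C6 are tied by the two-carbon C4–C5 bridge, the pericyclic array can only be a boat, a bicyclo[2.2.2]octane-like transition state whose C(OSi)–O bridge becomes the carboxyl group. The quaternary centre is controlled by the C6 carbinol configuration, since the cyclohexenyl group can reach C3 only on its own face of the lactone, which places the carboxyl carbon trans and ArCH2 cis to the C4 methyl group (cis to the alkenyl group in 20). The fusion CH is controlled by the suprafacial course on the cyclohexenyl unit with its vinylic hydrogen on the inside of the boat, so that this hydrogen ends cis to ArCH2 and the new bond lies syn to the methyl group and anti to the silyloxyethyl arm of the ring B quaternary carbon. The step needs O- rather than C-silylation and rearrangement rather than ionisation of the allylic C–O bond, which the fully substituted enolate carbon, the small silyl group and the non-polar solvent should favour.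

Step 12
Reactants: 24 (1S,2R,5S,8aR)-1-[(2,5-dimethoxyphenyl)methyl]-2,5-dimethyl-5-{2-[tri(propan-2-yl)silyloxy]ethyl}-1,2,3,5,6,7,8,8a-octahydronaphthalene-1-carboxylic acid
Product: 25 [(1S,2R,5S,8aR)-1-[(2,5-dimethoxyphenyl)methyl]-2,5-dimethyl-5-{2-[tri(propan-2-yl)silyloxy]ethyl}-1,2,3,5,6,7,8,8a-octahydronaphthalen-1-yl]methanol
Conditions: LiAlH4, THF, 0 → 65 °C
Reagents that add atoms: none
Why: LiAlH4 reduces the hindered carboxylic acid to the neopentyl primary alcohol (hydride reduction) and leaves the silyl ether, the alkene and the aryl ethers unchanged.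

Step 13
Reactants: 25 [(1S,2R,5S,8aR)-1-[(2,5-dimethoxyphenyl)methyl]-2,5-dimethyl-5-{2-[tri(propan-2-yl)silyloxy]ethyl}-1,2,3,5,6,7,8,8a-octahydronaphthalen-1-yl]methanol
Product: 26 (1S,2R,5S,8aR)-1-[(2,5-dimethoxyphenyl)methyl]-2,5-dimethyl-5-{2-[tri(propan-2-yl)silyloxy]ethyl}-1,2,3,5,6,7,8,8a-octahydronaphthalene-1-carbaldehyde
Conditions: Dess–Martin periodinane, CH2Cl2, 25 °C
Reagents that add atoms: none
Why: The hypervalent iodine reagent oxidises the hindered primary alcohol to the non-enolisable aldehyde under near-neutral conditions (Dess–Martin oxidation).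

Step 14
Reactants: 26 (1S,2R,5S,8aR)-1-[(2,5-dimethoxyphenyl)methyl]-2,5-dimethyl-5-{2-[tri(propan-2-yl)silyloxy]ethyl}-1,2,3,5,6,7,8,8a-octahydronaphthalene-1-carbaldehyde
Product: 29 2-[(1S,4aS,5R,6R)-5-[(2,5-dimethoxyphenyl)methyl]-1,5,6-trimethyl-1,2,3,4,4a,5,6,7-octahydronaphthalen-1-yl]ethan-1-ol, via hydrazone 27 (not isolated), via silyl ether 28 (not isolated)
Conditions: N2H4·H2O, diethylene glycol, 130 °C; KOH, 200 °C; then Bu4NF, THF, 25 °C
Reagents that add atoms: none
Why: The hydrazone of the α-quaternary aldehyde loses N2 under hot base to give the methyl group (Wolff–Kishner reduction, Huang-Minlon procedure), and fluoride then removes the silyl group, so that any silyl ether already cleaved by the hot base converges on the same alcohol.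

Step 15
Reactants: 29 2-[(1S,4aS,5R,6R)-5-[(2,5-dimethoxyphenyl)methyl]-1,5,6-trimethyl-1,2,3,4,4a,5,6,7-octahydronaphthalen-1-yl]ethan-1-ol
Product: 30 (1S,4aS,5R,6R)-5-[(2,5-dimethoxyphenyl)methyl]-1-(2-iodoethyl)-1,5,6-trimethyl-1,2,3,4,4a,5,6,7-octahydronaphthalene
Conditions: I2, PPh3, imidazole, CH2Cl2, 0 → 25 °C
Reagents that add atoms: iodine, II
Why: The iodophosphonium salt activates the primary alcohol for displacement by iodide (Appel-type iodination) under conditions that should not affect the trisubstituted alkene.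

Step 16
Reactants: 31 (S)-pulegone; 32 [2-(1,3-dioxan-2-yl)ethyl]magnesium bromide
Product: 34 (2R,5S)-2-[4-(1,3-dioxan-2-yl)-2-methylbutan-2-yl]-5-methylcyclohexan-1-one, via cis epimer 33 (not isolated)
Conditions: CuBr·SMe2 (10 mol %), THF, −30 → 0 °C; aq NH4Cl; then NaOMe (cat.), MeOH, 25 °C
Reagents that add atoms: none
Why: Copper-catalysed conjugate addition of the Grignard reagent to the s-cis enone builds the gem-dimethyl quaternary carbon (Kharasch-type 1,4-addition), and base equilibration places both ring substituents equatorial, so the 2,5-trans ketone with C2 (R) should predominate under thermodynamic control, the remaining cis epimer being removed by chromatography no later than enone 41.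

Step 17
Reactants: 34 (2R,5S)-2-[4-(1,3-dioxan-2-yl)-2-methylbutan-2-yl]-5-methylcyclohexan-1-one
Product: 36 (2R,3S,6R)-6-[4-(1,3-dioxan-2-yl)-2-methylbutan-2-yl]-2,3-dimethylcyclohexan-1-one, via lithium enolate 35 (not isolated)
Conditions: LiN(i-Pr)2, THF, −78 °C; MeI, −78 → 0 °C
Reagents that add atoms: iodomethane, CI
Why: The bulky amide base removes a proton from the unhindered CH2 group (kinetic enolate formation) and the enolate is methylated there, mainly trans to the neighbouring methyl group, at a centre that becomes trigonal in step 18.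

Step 18
Reactants: 36 (2R,3S,6R)-6-[4-(1,3-dioxan-2-yl)-2-methylbutan-2-yl]-2,3-dimethylcyclohexan-1-one
Product: 38 (3S,6R)-6-[4-(1,3-dioxan-2-yl)-2-methylbutan-2-yl]-2,3-dimethylcyclohex-1-en-1-yl trifluoromethanesulfonate, via potassium enolate 37 (not isolated)
Conditions: KN(SiMe3)2, THF, −78 → −20 °C; PhNTf2, −78 → 0 °C
Reagents that add atoms: N-phenylbis(trifluoromethanesulfonimide), O=S(=O)(N(c1ccccc1)S(=O)(=O)C(F)(F)F)C(F)(F)F
Why: Deprotonation should occur at the methyl-bearing α-carbon, because the other α-hydrogen is shielded by the adjacent quaternary carbon and its enolate would suffer allylic strain, and the enolate is trapped on oxygen (enol triflate formation).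

Step 19
Reactants: 38 (3S,6R)-6-[4-(1,3-dioxan-2-yl)-2-methylbutan-2-yl]-2,3-dimethylcyclohex-1-en-1-yl trifluoromethanesulfonate
Product: 39 (3S,6R)-2,3-dimethyl-6-(2-methyl-5-oxopentan-2-yl)cyclohex-1-en-1-yl trifluoromethanesulfonate
Conditions: 3 M HCl (aq), THF, 50 °C
Reagents that add atoms: water, O
Why: Aqueous acid hydrolyses the 1,3-dioxane to the aldehyde (acetal hydrolysis) under conditions to which the vinyl triflate is stable.

Step 20
Reactants: 39 (3S,6R)-2,3-dimethyl-6-(2-methyl-5-oxopentan-2-yl)cyclohex-1-en-1-yl trifluoromethanesulfonate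
Product: 40 (4aR,7S)-4,4,7,8-tetramethyl-1,2,3,4,4a,5,6,7-octahydronaphthalen-1-ol as a mixture of C1 epimers
Conditions: CrCl2 (6 equiv), NiCl2 (2 mol %), DMF, 25 °C
Reagents that add atoms: none
Why: Zerovalent nickel inserts into the vinyl triflate and transmetallation gives a vinyl species of trivalent chromium that adds to the tethered aldehyde, closing ring D as a six-membered ring (intramolecular Nozaki–Hiyama–Kishi reaction).

Step 21
Reactants: 40 (4aR,7S)-4,4,7,8-tetramethyl-1,2,3,4,4a,5,6,7-octahydronaphthalen-1-ol as a mixture of C1 epimers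
Product: 41 (4aR,7S)-4,4,7,8-tetramethyl-3,4,4a,5,6,7-hexahydronaphthalen-1(2H)-one
Conditions: Dess–Martin periodinane, CH2Cl2, 25 °C
Reagents that add atoms: none
Why: Oxidation of the allylic alcohol (Dess–Martin oxidation) removes the uncontrolled carbinol centre and gives one tetrasubstituted enone.

Step 22
Reactants: 41 (4aR,7S)-4,4,7,8-tetramethyl-3,4,4a,5,6,7-hexahydronaphthalen-1(2H)-one
Product: 42 (1R,4aR,7S)-4,4,7,8-tetramethyl-1,2,3,4,4a,5,6,7-octahydronaphthalen-1-ol
Conditions: (S)-Me-CBS oxazaborolidine (0.5 equiv), BH3·SMe2, THF, −20 °C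
Reagents that add atoms: none
Why: Corey–Bakshi–Shibata reduction with the (S)-catalyst, the tetrasubstituted alkenyl carbon acting as the large group, should give the (1R)-alcohol, whose hydroxyl group is pseudoaxial, cis to the ring-fusion hydrogen and free of allylic strain with the C8 methyl group, so reagent and substrate preferences coincide.

Step 23
Reactants: 42 (1R,4aR,7S)-4,4,7,8-tetramethyl-1,2,3,4,4a,5,6,7-octahydronaphthalen-1-ol
Product: 43 (1R,4aR,7S)-4,4,7,8-tetramethyl-1,2,3,4,4a,5,6,7-octahydronaphthalen-1-yl pyridine-2-carboxylate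
Conditions: picolinic acid, DCC, DMAP (cat.), CH2Cl2, 25 °C
Reagents that add atoms: pyridine-2-carboxylic acid, OC(=O)c1ccccn1
Why: Carbodiimide activation with DMAP esterifies the secondary allylic alcohol with retention (Steglich esterification) and installs the chelating picolinate leaving group.

Step 24
Reactants: 30 (1S,4aS,5R,6R)-5-[(2,5-dimethoxyphenyl)methyl]-1-(2-iodoethyl)-1,5,6-trimethyl-1,2,3,4,4a,5,6,7-octahydronaphthalene; 43 (1R,4aR,7S)-4,4,7,8-tetramethyl-1,2,3,4,4a,5,6,7-octahydronaphthalen-1-yl pyridine-2-carboxylate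
Product: 46 (1S,4aS,5R,6R)-5-[(2,5-dimethoxyphenyl)methyl]-1,5,6-trimethyl-1-{2-[(1R,2S,4aR)-1,2,5,5-tetramethyl-1,2,3,4,4a,5,6,7-octahydronaphthalen-1-yl]ethyl}-1,2,3,4,4a,5,6,7-octahydronaphthalene, via alkyllithium 44 (not isolated), via Grignard reagent 45 (not isolated)
Conditions: t-BuLi (2 equiv), Et2O/pentane, −78 °C; MgBr2·OEt2, −78 → 0 °C; then 43, CuBr·SMe2 (20 mol %), THF, −30 → 0 °C
Reagents that add atoms: none
Why: Iodine–lithium exchange and transmetallation give the primary Grignard reagent, and under copper catalysis the magnesium-chelated picolinate, held pseudoaxial by allylic strain with the C8 methyl group, is displaced with allylic transposition by attack at C8 on the face opposite to the leaving group (copper-catalysed anti SN2′ allylic substitution), which should put the chain trans to the C7 methyl group, create the quaternary centre with the (R) configuration and leave the alkene at C8a=C1.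

Step 25
Reactants: 46 (1S,4aS,5R,6R)-5-[(2,5-dimethoxyphenyl)methyl]-1,5,6-trimethyl-1-{2-[(1R,2S,4aR)-1,2,5,5-tetramethyl-1,2,3,4,4a,5,6,7-octahydronaphthalen-1-yl]ethyl}-1,2,3,4,4a,5,6,7-octahydronaphthalene
Product: 48 hydroquinone corresponding to 46 (both OCH3 replaced by OH), via quinone 47 (not isolated)
Conditions: (NH4)2Ce(NO3)6, MeCN/H2O, 0 °C; then Na2S2O4, EtOAc/H2O, 25 °C
Reagents that add atoms: water, O
Why: Tetravalent cerium oxidises the electron-rich 1,4-dimethoxyarene to the benzoquinone with loss of both methyl groups as methanol (oxidative demethylation), and dithionite reduces the quinone to the hydroquinone without affecting the two trisubstituted alkenes.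

Step 26
Reactants: 48 hydroquinone corresponding to 46 (both OCH3 replaced by OH)
Product: 50 target, via pyridinium salt 49 (not isolated)
Conditions: SO3·pyridine, pyridine, 25 → 50 °C; then sulfonic acid resin (H+ form), MeOH/H2O, 0 °C
Reagents that add atoms: sulfur trioxide–pyridine complex, [O-]S(=O)(=O)[n+]1ccccc1
Why: The pyridine–SO3 complex transfers SO3 to both phenolic oxygens (O-sulfation), and exchange of the pyridinium counter-ions for protons on the resin at 0 °C should give the bis(hydrogen sulfate).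

Compound list

1 | 2-methylcyclohexan-1-one (racemic) | CC1CCCCC1=O | starting material
2 | trimethyl[(2-methylcyclohex-1-en-1-yl)oxy]silane | CC1=C(O[Si](C)(C)C)CCCC1 | intermediate
3 | allyl chloroformate | C=CCOC(=O)Cl | starting material
4 | lithium 2-methylcyclohex-1-en-1-olate | CC1=C(O[Li])CCCC1 | intermediate (not isolated)
5 | allyl 2-methylcyclohex-1-en-1-yl carbonate | CC1=C(OC(=O)OCC=C)CCCC1 | intermediate
6 | (2S)-2-allyl-2-methylcyclohexan-1-one | C=CC[C@]1(C)CCCCC1=O | intermediate
7 | 2-[(1S)-1-methyl-2-oxocyclohexyl]acetaldehyde | O=CC[C@]1(C)CCCCC1=O | intermediate (not isolated)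
8 | (2S)-2-(2-hydroxyethyl)-2-methylcyclohexan-1-one | OCC[C@]1(C)CCCCC1=O | intermediate
9 | (2S)-2-methyl-2-{2-[tri(propan-2-yl)silyloxy]ethyl}cyclohexan-1-one | CC(C)[Si](OCC[C@]1(C)CCCCC1=O)(C(C)C)C(C)C | intermediate
10 | N′-[(2S)-2-methyl-2-{2-[tri(propan-2-yl)silyloxy]ethyl}cyclohexylidene]-2,4,6-tri(propan-2-yl)benzenesulfonohydrazide (N–S unit anti to the quaternary carbon) | CC(C)[Si](OCC[C@]1(C)CCCCC1=NNS(=O)(=O)c1c(C(C)C)cc(C(C)C)cc1C(C)C)(C(C)C)C(C)C | intermediate
11 | methyl hydrogen (R)-3-methylglutarate, (3R)-5-methoxy-3-methyl-5-oxopentanoic acid | COC(=O)C[C@H](C)CC(=O)O | starting material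
12 | methyl (3S)-5-chloro-3-methyl-5-oxopentanoate | COC(=O)C[C@H](C)CC(=O)Cl | intermediate
13 | [(6S)-6-methyl-6-{2-[tri(propan-2-yl)silyloxy]ethyl}cyclohex-1-en-1-yl]lithium | [Li]C1=CCCC[C@@]1(C)CCO[Si](C(C)C)(C(C)C)C(C)C | intermediate (not isolated)
14 | chloro[(6S)-6-methyl-6-{2-[tri(propan-2-yl)silyloxy]ethyl}cyclohex-1-en-1-yl]zinc | Cl[Zn]C1=CCCC[C@@]1(C)CCO[Si](C(C)C)(C(C)C)C(C)C | intermediate (not isolated)
15 | methyl (3R)-3-methyl-5-[(6S)-6-methyl-6-{2-[tri(propan-2-yl)silyloxy]ethyl}cyclohex-1-en-1-yl]-5-oxopentanoate | COC(=O)C[C@H](C)CC(=O)C1=CCCC[C@@]1(C)CCO[Si](C(C)C)(C(C)C)C(C)C | intermediate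
16 | methyl (3R,5R)-5-hydroxy-3-methyl-5-[(6S)-6-methyl-6-{2-[tri(propan-2-yl)silyloxy]ethyl}cyclohex-1-en-1-yl]pentanoate | COC(=O)C[C@H](C)C[C@H](C1=CCCC[C@@]1(C)CCO[Si](C(C)C)(C(C)C)C(C)C)O | intermediate (not isolated)
17 | (4R,6R)-4-methyl-6-[(6S)-6-methyl-6-{2-[tri(propan-2-yl)silyloxy]ethyl}cyclohex-1-en-1-yl]oxan-2-one (cis lactone) | C[C@@H]1C[C@H](C2=CCCC[C@@]2(C)CCO[Si](C(C)C)(C(C)C)C(C)C)OC(=O)C1 | intermediate
18 | 2,5-dimethoxybenzyl chloride | COc1ccc(OC)c(CCl)c1 | starting material
19 | lithium enolate of lactone 17 | C[C@@H]1C[C@H](C2=CCCC[C@@]2(C)CCO[Si](C(C)C)(C(C)C)C(C)C)OC(O[Li])=C1 | intermediate (not isolated)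
20 | (3S,4R,6R)-3-[(2,5-dimethoxyphenyl)methyl]-4-methyl-6-[(6S)-6-methyl-6-{2-[tri(propan-2-yl)silyloxy]ethyl}cyclohex-1-en-1-yl]oxan-2-one | C[C@@H]1C[C@H](C2=CCCC[C@@]2(C)CCO[Si](C(C)C)(C(C)C)C(C)C)OC(=O)[C@H]1Cc1cc(OC)ccc1OC | intermediate (key-step precursor)
21 | lithium enolate of lactone 20 | C[C@@H]1C[C@H](C2=CCCC[C@@]2(C)CCO[Si](C(C)C)(C(C)C)C(C)C)OC(O[Li])=C1Cc1cc(OC)ccc1OC | intermediate (not isolated)
22 | trimethylsilyl ketene acetal of lactone 20 | C[C@@H]1C[C@H](C2=CCCC[C@@]2(C)CCO[Si](C(C)C)(C(C)C)C(C)C)OC(O[Si](C)(C)C)=C1Cc1cc(OC)ccc1OC | intermediate (not isolated)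
23 | trimethylsilyl ester of acid 24 | C[C@@H]1CC=C2[C@@H](CCC[C@@]2(C)CCO[Si](C(C)C)(C(C)C)C(C)C)[C@]1(C(=O)O[Si](C)(C)C)Cc1cc(OC)ccc1OC | intermediate (not isolated)
24 | (1S,2R,5S,8aR)-1-[(2,5-dimethoxyphenyl)methyl]-2,5-dimethyl-5-{2-[tri(propan-2-yl)silyloxy]ethyl}-1,2,3,5,6,7,8,8a-octahydronaphthalene-1-carboxylic acid | C[C@@H]1CC=C2[C@@H](CCC[C@@]2(C)CCO[Si](C(C)C)(C(C)C)C(C)C)[C@]1(C(=O)O)Cc1cc(OC)ccc1OC | intermediate (key-step product)
25 | [(1S,2R,5S,8aR)-1-[(2,5-dimethoxyphenyl)methyl]-2,5-dimethyl-5-{2-[tri(propan-2-yl)silyloxy]ethyl}-1,2,3,5,6,7,8,8a-octahydronaphthalen-1-yl]methanol | C[C@@H]1CC=C2[C@@H](CCC[C@@]2(C)CCO[Si](C(C)C)(C(C)C)C(C)C)[C@]1(CO)Cc1cc(OC)ccc1OC | intermediate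
26 | (1S,2R,5S,8aR)-1-[(2,5-dimethoxyphenyl)methyl]-2,5-dimethyl-5-{2-[tri(propan-2-yl)silyloxy]ethyl}-1,2,3,5,6,7,8,8a-octahydronaphthalene-1-carbaldehyde | C[C@@H]1CC=C2[C@@H](CCC[C@@]2(C)CCO[Si](C(C)C)(C(C)C)C(C)C)[C@]1(C=O)Cc1cc(OC)ccc1OC | intermediate
27 | hydrazone of aldehyde 26 | C[C@@H]1CC=C2[C@@H](CCC[C@@]2(C)CCO[Si](C(C)C)(C(C)C)C(C)C)[C@]1(C=NN)Cc1cc(OC)ccc1OC | intermediate (not isolated)
28 | tri(propan-2-yl)silyl ether of alcohol 29 | C[C@@H]1CC=C2[C@@H](CCC[C@@]2(C)CCO[Si](C(C)C)(C(C)C)C(C)C)[C@]1(C)Cc1cc(OC)ccc1OC | intermediate (not isolated)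
29 | 2-[(1S,4aS,5R,6R)-5-[(2,5-dimethoxyphenyl)methyl]-1,5,6-trimethyl-1,2,3,4,4a,5,6,7-octahydronaphthalen-1-yl]ethan-1-ol | C[C@@H]1CC=C2[C@@H](CCC[C@@]2(C)CCO)[C@]1(C)Cc1cc(OC)ccc1OC | intermediate
30 | (1S,4aS,5R,6R)-5-[(2,5-dimethoxyphenyl)methyl]-1-(2-iodoethyl)-1,5,6-trimethyl-1,2,3,4,4a,5,6,7-octahydronaphthalene | C[C@@H]1CC=C2[C@@H](CCC[C@@]2(C)CCI)[C@]1(C)Cc1cc(OC)ccc1OC | intermediate
31 | (S)-pulegone, (5S)-5-methyl-2-(propan-2-ylidene)cyclohexan-1-one | C[C@H]1CCC(=C(C)C)C(=O)C1 | starting material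
32 | [2-(1,3-dioxan-2-yl)ethyl]magnesium bromide (THF solution) | Br[Mg]CCC1OCCCO1 | starting material
33 | (2S,5S)-2-[4-(1,3-dioxan-2-yl)-2-methylbutan-2-yl]-5-methylcyclohexan-1-one (cis epimer) | C[C@H]1CC[C@@H](C(C)(C)CCC2OCCCO2)C(=O)C1 | intermediate (not isolated)
34 | (2R,5S)-2-[4-(1,3-dioxan-2-yl)-2-methylbutan-2-yl]-5-methylcyclohexan-1-one (trans) | C[C@H]1CC[C@H](C(C)(C)CCC2OCCCO2)C(=O)C1 | intermediate
35 | kinetic lithium enolate of ketone 34 | C[C@H]1CC[C@H](C(C)(C)CCC2OCCCO2)C(O[Li])=C1 | intermediate (not isolated)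
36 | (2R,3S,6R)-6-[4-(1,3-dioxan-2-yl)-2-methylbutan-2-yl]-2,3-dimethylcyclohexan-1-one | C[C@H]1CC[C@H](C(C)(C)CCC2OCCCO2)C(=O)[C@@H]1C | intermediate
37 | potassium enolate of ketone 36 (towards the methyl-bearing carbon) | C[C@H]1CC[C@H](C(C)(C)CCC2OCCCO2)C(O[K])=C1C | intermediate (not isolated)
38 | (3S,6R)-6-[4-(1,3-dioxan-2-yl)-2-methylbutan-2-yl]-2,3-dimethylcyclohex-1-en-1-yl trifluoromethanesulfonate | C[C@H]1CC[C@H](C(C)(C)CCC2OCCCO2)C(OS(=O)(=O)C(F)(F)F)=C1C | intermediate
39 | (3S,6R)-2,3-dimethyl-6-(2-methyl-5-oxopentan-2-yl)cyclohex-1-en-1-yl trifluoromethanesulfonate | C[C@H]1CC[C@H](C(C)(C)CCC=O)C(OS(=O)(=O)C(F)(F)F)=C1C | intermediate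
40 | (4aR,7S)-4,4,7,8-tetramethyl-1,2,3,4,4a,5,6,7-octahydronaphthalen-1-ol (both C1 epimers) | C[C@H]1CC[C@@H]2C(C)(C)CCC(O)C2=C1C | intermediate
41 | (4aR,7S)-4,4,7,8-tetramethyl-3,4,4a,5,6,7-hexahydronaphthalen-1(2H)-one | C[C@H]1CC[C@@H]2C(C)(C)CCC(=O)C2=C1C | intermediate
42 | (1R,4aR,7S)-4,4,7,8-tetramethyl-1,2,3,4,4a,5,6,7-octahydronaphthalen-1-ol (OH cis to the ring-fusion H) | C[C@H]1CC[C@@H]2C(C)(C)CC[C@@H](O)C2=C1C | intermediate
43 | (1R,4aR,7S)-4,4,7,8-tetramethyl-1,2,3,4,4a,5,6,7-octahydronaphthalen-1-yl pyridine-2-carboxylate | C[C@H]1CC[C@@H]2C(C)(C)CC[C@@H](OC(=O)c3ccccn3)C2=C1C | intermediate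
44 | alkyllithium from iodide 30 (Li in place of I) | C[C@@H]1CC=C2[C@@H](CCC[C@@]2(C)CC[Li])[C@]1(C)Cc1cc(OC)ccc1OC | intermediate (not isolated)
45 | alkylmagnesium bromide from iodide 30 (MgBr in place of I) | C[C@@H]1CC=C2[C@@H](CCC[C@@]2(C)CC[Mg]Br)[C@]1(C)Cc1cc(OC)ccc1OC | intermediate (not isolated)
46 | (1S,4aS,5R,6R)-5-[(2,5-dimethoxyphenyl)methyl]-1,5,6-trimethyl-1-{2-[(1R,2S,4aR)-1,2,5,5-tetramethyl-1,2,3,4,4a,5,6,7-octahydronaphthalen-1-yl]ethyl}-1,2,3,4,4a,5,6,7-octahydronaphthalene | C[C@@H]1CC=C2[C@@H](CCC[C@@]2(C)CC[C@@]2(C)C3=CCCC(C)(C)[C@H]3CC[C@@H]2C)[C@]1(C)Cc1cc(OC)ccc1OC | intermediate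
47 | 2-substituted 1,4-benzoquinone corresponding to 46 | C[C@@H]1CC=C2[C@@H](CCC[C@@]2(C)CC[C@@]2(C)C3=CCCC(C)(C)[C@H]3CC[C@@H]2C)[C@]1(C)CC1=CC(=O)C=CC1=O | intermediate (not isolated)
48 | hydroquinone corresponding to 46 (benzene-1,4-diol) | C[C@@H]1CC=C2[C@@H](CCC[C@@]2(C)CC[C@@]2(C)C3=CCCC(C)(C)[C@H]3CC[C@@H]2C)[C@]1(C)Cc1cc(O)ccc1O | intermediate
49 | bis(pyridinium) salt of the bis-sulfate of 48 | C[C@@H]1CC=C2[C@@H](CCC[C@@]2(C)CC[C@@]2(C)C3=CCCC(C)(C)[C@H]3CC[C@@H]2C)[C@]1(C)Cc1cc(OS(=O)(=O)[O-])ccc1OS(=O)(=O)[O-].c1cc[nH+]cc1.c1cc[nH+]cc1 | intermediate (not isolated)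
50 | bis(hydrogen sulfate) of hydroquinone 48 | C[C@@H]1CC=C2[C@@H](CCC[C@@]2(C)CC[C@@]2(C)C3=CCCC(C)(C)[C@H]3CC[C@@H]2C)[C@]1(C)Cc1cc(OS(=O)(=O)O)ccc1OS(=O)(=O)O | target

Total step count: 26 steps.
Longest linear sequence: 17 steps (steps 1–6, 8–15 and 24–26). The ring C/D branch (steps 16–23) has 8 steps before the coupling, and step 7 is a one-step side branch.

Steps most likely to fail

1. Step 11 (key step). What may go wrong: the boat is crowded, because the silyloxy group lies over the ring B quaternary carbon and ArCH2 eclipses the ring B CH2 at the forming bond. Ionisation of the allylic C–O bond or elimination to a diene acid may then outrun the sigmatropic shift.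
Fallback (ring A by cycloaddition; sets out from hydrazone 10 and chloride 18, comes back at aldehyde 26): vinyllithium 13, made from 10 as in step 8, is transmetallated with ZnCl2 and coupled with vinyl bromide under Pd(PPh3)4 catalysis to give the diene F1. Chloride 18 alkylates the sodium salt of triethyl phosphonoacetate to give the phosphonate F2. Horner–Wadsworth–Emmons reaction of F2 with acetaldehyde gives the (E)-enoate F3, i-Bu2AlH reduces it to the allylic alcohol F4, and MnO2 oxidises this to the (E)-enal F5. A Diels–Alder reaction of the diene F1 with the enal F5, promoted by Me2AlCl in CH2Cl2 at −78 to −20 °C, should then give aldehyde 26. The outcome relies on ortho regiochemistry, the formyl group endo, and approach anti to the silyloxyethyl arm. The route continues with step 14.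

2. Step 24. What may go wrong: direct substitution at the carbinol carbon instead of attack at the fully substituted alkene carbon, or loss of the organomagnesium reagent by protonation before it reacts, so that conversion stays low.
Fallback (conjugate addition in place of allylic substitution; sets out from iodide 30 and enone 41, comes back at 46): the Grignard reagent 45 from 30 is added to enone 41 with CuBr·SMe2 and Me3SiCl in THF at −78 to −20 °C. Attack anti to the C7 methyl group should give the silyl enol ether F6 with the quaternary centre in place. MeLi regenerates the enolate, which PhNTf2 converts into the enol triflate F7. Reduction of F7 with Pd(OAc)2, PPh3, HCO2H and Bu3N in DMF at 60 °C gives 46.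

3. Step 8. What may go wrong: quenching of the vinyllithium, consumption of the acid chloride by the lithium sulfinate formed beside it, or slow acylation of the hindered vinylzinc species.
Fallback (chromium-mediated addition to an aldehyde, then oxidation; sets out from ketone 9 and acid chloride 12, comes back at enone 15): ketone 9 is converted with LiN(i-Pr)2 and PhNTf2 into the enol triflate F8. Acid chloride 12 is reduced with H2 over Pd/BaSO4 in the presence of 2,6-lutidine (Rosenmund reduction) to the aldehyde F9. Coupling of F8 with F9 by CrCl2 and catalytic NiCl2 in DMF gives hydroxy ester 16 together with its C5 epimer F10. Dess–Martin oxidation of this mixture gives enone 15.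

Further compounds

F1 | step 11 | tri(propan-2-yl){2-[(1S)-2-ethenyl-1-methylcyclohex-2-en-1-yl]ethoxy}silane | C=CC1=CCCC[C@@]1(C)CCO[Si](C(C)C)(C(C)C)C(C)C
F2 | step 11 | ethyl 2-(diethoxyphosphoryl)-3-(2,5-dimethoxyphenyl)propanoate | CCOC(=O)C(Cc1cc(OC)ccc1OC)P(=O)(OCC)OCC
F3 | step 11 | ethyl (2E)-2-[(2,5-dimethoxyphenyl)methyl]but-2-enoate | C/C=C(\Cc1cc(OC)ccc1OC)C(=O)OCC
F4 | step 11 | (2E)-2-[(2,5-dimethoxyphenyl)methyl]but-2-en-1-ol | C/C=C(\Cc1cc(OC)ccc1OC)CO
F5 | step 11 | (2E)-2-[(2,5-dimethoxyphenyl)methyl]but-2-enal | C/C=C(\Cc1cc(OC)ccc1OC)C=O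
F6 | step 24 | trimethylsilyl enol ether of the conjugate adduct of 45 and 41 | C[C@@H]1CC=C2[C@@H](CCC[C@@]2(C)CC[C@@]2(C)C3=C(O[Si](C)(C)C)CCC(C)(C)[C@H]3CC[C@@H]2C)[C@]1(C)Cc1cc(OC)ccc1OC
F7 | step 24 | enol triflate corresponding to F6 (OSO2CF3 on the ring D alkene carbon of 46) | C[C@@H]1CC=C2[C@@H](CCC[C@@]2(C)CC[C@@]2(C)C3=C(OS(=O)(=O)C(F)(F)F)CCC(C)(C)[C@H]3CC[C@@H]2C)[C@]1(C)Cc1cc(OC)ccc1OC
F8 | step 8 | (6S)-6-methyl-6-{2-[tri(propan-2-yl)silyloxy]ethyl}cyclohex-1-en-1-yl trifluoromethanesulfonate | C[C@@]1(CCO[Si](C(C)C)(C(C)C)C(C)C)CCCC=C1OS(=O)(=O)C(F)(F)F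
F9 | step 8 | methyl (3R)-3-methyl-5-oxopentanoate | COC(=O)C[C@H](C)CC=O
F10 | step 8 | methyl (3R,5S)-5-hydroxy-3-methyl-5-[(6S)-6-methyl-6-{2-[tri(propan-2-yl)silyloxy]ethyl}cyclohex-1-en-1-yl]pentanoate | COC(=O)C[C@H](C)C[C@@H](C1=CCCC[C@@]1(C)CCO[Si](C(C)C)(C(C)C)C(C)C)O
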